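**Plan**

- Retrosynthesis: the O5 and O4' benzyl ethers come off last. Ring C (the pyranone: O1, C2, C3, C4) is cut at C4a–C4, C4–C3 and O1–C2 into an ortho-iodophenol, carbon monoxide and 4-benzyloxyphenylacetylene. The C–I bond goes back to C–H, and ring A with its C8 side chain goes back to the opened lactone of a 4-phenylcoumarin.
- Forward: ring A and the three chain carbons are already present in 5,7-dihydroxy-4-phenylcoumarin. Its 7-hydroxyl (the future O5 of the flavone) is benzylated, the 5-hydroxyl acetylated, the C3–C4 double bond reduced, lactone and acetate cleaved and the ring iodinated. Ring C then closes in the carbonylative annulation, which also brings in ring B, and hydrogenolysis ends the route.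
- Enabling feature: in the opened salt, ring A carries the chain at C1, oxido groups at C2 and C6 and the benzyl ether at C4, so C3 and C5 are equivalent. Mono-iodination therefore places iodine (future C4a) between the benzyl ether (future O5) and a free hydroxyl (future O1) whose carbon (future C8a) is bonded to the chain-bearing carbon (future C8). The other hydroxyl (future O7) is para to iodine, so the pyranone ring (O1, C2, C3, C4) can only close beside C8.
- Stereochemistry: the single stereocentre (R, the benzylic carbon on C8) is set by ligand-controlled copper hydride conjugate reduction of the coumarin and is not touched afterwards.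

Key step: step 5

**Remarks (assumptions)**

- Compounds 1, 7 and 8 are taken as commercial.
- (R)-DTBM-SEGPHOS is assumed to deliver hydride to the C4 face that gives the R lactone; if the sense proves opposite, the S ligand is used and nothing else changes.
- The carboxyl group is carried through the annulation as the free acid (carboxylate under the amine), because an aryl lactone would be opened by diethylamine to a diethylamide.
- Coumarin numbering is used for 1–4 and flavone numbering (rings A, B, C) for 11 and 12. In 5, 6, 9 and 10 the ring A carbon that bears the chain is C1.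

**Route**

Step 1
Reactants: 1 5,7-dihydroxy-4-phenylcoumarin
Product: 2 7-(benzyloxy)-5-hydroxy-4-phenylcoumarin
Conditions: BnBr (1.05 equiv), K2CO3 (1.1 equiv), acetone, reflux
Reagents that add atoms: benzyl bromide, BrCc1ccccc1
Why: Williamson etherification with one equivalent of halide should take place at the 7-hydroxyl, which is the more acidic (a vinylogous acid through C4a–C4=C3–C2=O) and unhindered one, whereas the 5-hydroxyl is shielded by the peri 4-phenyl group.

Step 2
Reactants: 2 7-(benzyloxy)-5-hydroxy-4-phenylcoumarin
Product: 3 7-(benzyloxy)-2-oxo-4-phenyl-2H-chromen-5-yl acetate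
Conditions: Ac2O, pyridine, DMAP (cat.), CH2Cl2, rt
Reagents that add atoms: acetic anhydride, CC(=O)OC(C)=O
Why: DMAP-catalysed O-acylation caps the remaining phenol, which would otherwise consume hydride in step 3, as an ester that the hydroxide of step 4 removes together with the lactone, so no separate deprotection is needed.

Step 3
Reactants: 3 7-(benzyloxy)-2-oxo-4-phenyl-2H-chromen-5-yl acetate
Product: 4 (4R)-7-(benzyloxy)-2-oxo-4-phenyl-3,4-dihydro-2H-chromen-5-yl acetate
Conditions: Cu(OAc)2·H2O (3 mol %), (R)-DTBM-SEGPHOS (3 mol %), (EtO)2MeSiH (1.3 equiv), t-BuOH (1.3 equiv), toluene, 0 °C to rt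
Reagents that add atoms: none
Why: Copper hydride asymmetric conjugate reduction of a 4-arylcoumarin: the ligated copper hydride should add hydride to one face of C4 and tert-butanol should protonate the copper enolate at C3, so the bisphosphine sets the R configuration at C4, while the limited amount of silane guards against further reduction of the lactone.

Step 4
Reactants: 4 (4R)-7-(benzyloxy)-2-oxo-4-phenyl-3,4-dihydro-2H-chromen-5-yl acetate
Product: 6 (R)-3-[4-(benzyloxy)-2,6-dihydroxy-3-iodophenyl]-3-phenylpropanoic acid, via trisodium ring-opened salt 5 (not isolated)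
Conditions: NaOH (4 equiv), THF/H2O, 0 °C to rt, Ar; then I2 (1.0 equiv) in THF, 0 °C; then aq HCl to pH 4–5, 0 °C, extraction, no heating; used at once
Reagents that add atoms: sodium hydroxide, [Na+].[OH-]; iodine, II
Why: Saponification cleaves both the aryl acetate and the aryl lactone, which leaves C3 and C5 of ring A equivalent, so electrophilic aromatic iodination of the phenoxide can give only one mono-iodide, with iodine between the benzyl ether and a hydroxyl; the stereocentre has no acidic hydrogen and is not affected.

Step 5
Reactants: 6 (R)-3-[4-(benzyloxy)-2,6-dihydroxy-3-iodophenyl]-3-phenylpropanoic acid; 7 1-(benzyloxy)-4-ethynylbenzene; 8 carbon monoxide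
Product: 11 (R)-3-{5-(benzyloxy)-2-[4-(benzyloxy)phenyl]-7-hydroxy-4-oxo-4H-chromen-8-yl}-3-phenylpropanoic acid, via hydroxyaryl ynone 9 (not isolated), via diethylamino enone 10 (not isolated)
Conditions: PdCl2(PPh3)2 (5 mol %), CO (20 bar), Et2NH/DMF (1:1), 120 °C
Reagents that add atoms: none
Why: The divalent palladium precatalyst is reduced in situ to zerovalent palladium, which inserts into the C–I bond of 6; CO insertion gives an aroylpalladium species, and alkynyl transfer from 7 followed by reductive elimination should give ynone 9 (C4a–C4 and C4–C3). Diethylamine then adds to the ynone to give β-amino enone 10, and the hydroxyl ortho to the acyl group attacks the amine-bearing carbon and expels diethylamine, which forms O1–C2 and closes ring C in the 6-endo sense (addition–elimination) and not in the 5-exo sense that would lead to an aurone. The closest known reaction type is the palladium-catalysed carbonylative Sonogashira coupling–cyclisation of 2-iodophenols with terminal arylacetylenes to flavones. No stereocentre is formed, and the existing benzylic one has no acidic hydrogen and lies away from all bond-forming sites. The selectivity needed is closure beside C8 and not beside C6: in 6 the iodine lies between the benzyl ether (O5) and a free hydroxyl on the carbon next to the chain-bearing carbon, while the second hydroxyl (future O7) is para to the iodide and cannot reach the ynone. The acid is present as its diethylammonium carboxylate, which is inert to the amine and cannot lactonise.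

Step 6
Reactants: 11 (R)-3-{5-(benzyloxy)-2-[4-(benzyloxy)phenyl]-7-hydroxy-4-oxo-4H-chromen-8-yl}-3-phenylpropanoic acid
Product: 12 (R)-3-[5,7-dihydroxy-2-(4-hydroxyphenyl)-4-oxo-4H-chromen-8-yl]-3-phenylpropanoic acid
Conditions: H2 (1 atm), Pd/C (10 wt %), THF/EtOAc, rt; filtration and evaporation without acid
Reagents that add atoms: none
Why: Hydrogenolysis of the two aryl benzyl ethers at neutral pH should free O5 and O4' without reducing the pyranone double bond (a vinylogous ester) or touching the benzylic C–C stereocentre, and the absence of acid keeps the 7-hydroxyl from lactonising with the carboxylic acid.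

**Compound list**

1 | 5,7-dihydroxy-4-phenylcoumarin | O=c1cc(-c2ccccc2)c2c(O)cc(O)cc2o1 | starting material
2 | 7-(benzyloxy)-5-hydroxy-4-phenylcoumarin | O=c1cc(-c2ccccc2)c2c(O)cc(OCc3ccccc3)cc2o1 | intermediate
3 | 7-(benzyloxy)-2-oxo-4-phenyl-2H-chromen-5-yl acetate | CC(=O)Oc1cc(OCc2ccccc2)cc2oc(=O)cc(-c3ccccc3)c12 | intermediate
4 | (4R)-7-(benzyloxy)-2-oxo-4-phenyl-3,4-dihydro-2H-chromen-5-yl acetate | O=C1C[C@H](c2ccccc2)c2c(OC(C)=O)cc(OCc3ccccc3)cc2O1 | intermediate
5 | trisodium (R)-3-[4-(benzyloxy)-2,6-dioxidophenyl]-3-phenylpropanoate | [Na+].[Na+].[Na+].[O-]C(=O)C[C@H](c1ccccc1)c1c([O-])cc(OCc2ccccc2)cc1[O-] | intermediate (not isolated)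
6 | (R)-3-[4-(benzyloxy)-2,6-dihydroxy-3-iodophenyl]-3-phenylpropanoic acid | OC(=O)C[C@H](c1ccccc1)c1c(O)cc(OCc2ccccc2)c(I)c1O | intermediate
7 | 1-(benzyloxy)-4-ethynylbenzene | C#Cc1ccc(OCc2ccccc2)cc1 | starting material
8 | carbon monoxide | [C-]#[O+] | starting material
9 | (R)-3-[4-(benzyloxy)-3-{3-[4-(benzyloxy)phenyl]prop-2-ynoyl}-2,6-dihydroxyphenyl]-3-phenylpropanoic acid | OC(=O)C[C@H](c1ccccc1)c1c(O)cc(OCc2ccccc2)c(C(=O)C#Cc2ccc(OCc3ccccc3)cc2)c1O | intermediate (not isolated)
10 | (R)-3-[4-(benzyloxy)-3-{(E)-3-[4-(benzyloxy)phenyl]-3-(diethylamino)prop-2-enoyl}-2,6-dihydroxyphenyl]-3-phenylpropanoic acid | OC(=O)C[C@H](c1ccccc1)c1c(O)cc(OCc2ccccc2)c(C(=O)/C=C(/N(CC)CC)c2ccc(OCc3ccccc3)cc2)c1O | intermediate (not isolated)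
11 | (R)-3-{5-(benzyloxy)-2-[4-(benzyloxy)phenyl]-7-hydroxy-4-oxo-4H-chromen-8-yl}-3-phenylpropanoic acid | OC(=O)C[C@H](c1ccccc1)c1c(O)cc(OCc2ccccc2)c2c(=O)cc(-c3ccc(OCc4ccccc4)cc3)oc12 | intermediate
12 | (R)-3-[5,7-dihydroxy-2-(4-hydroxyphenyl)-4-oxo-4H-chromen-8-yl]-3-phenylpropanoic acid | O=C(O)C[C@H](c1ccccc1)c1c(O)cc(O)c2c(=O)cc(-c3ccc(O)cc3)oc12 | target

**Step count and risks**

Total steps: 6. Longest linear sequence: 6 steps (1 to 12); 7 and 8 enter at step 5.

Step 3. Hydride transfer to the crowded, fully substituted C4 may be slow, and the twisted 4-phenyl group and the peri acetate may weaken the facial discrimination. The product lactone may also be reduced further to the lactol. The fallback sets out from 3 and returns at 5. Hydroxide opens the coumarin lactone and cleaves the acetate of 3 (NaOH, MeOH/H2O), giving trisodium (Z)-3-[4-(benzyloxy)-2,6-dioxidophenyl]-3-phenylprop-2-enoate F1. Its double bond is then hydrogenated with [Rh(cod)Cl]2 and CHIRAPHOS (whichever enantiomer leads to the R acid) under H2 pressure. This should give the trisodium salt 5 directly, and the route continues with the iodine addition of step 4. Any shortfall in enantiomeric purity would be made up by crystallising acid 6 or one of its amine salts.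

Step 5. Oxidative addition into the electron-rich, doubly ortho-substituted iodide may be slow. Diethylamine may capture the aroylpalladium species as a diethylamide before the alkyne does, and part of the ynone may close in the 5-exo sense. The fallback sets out from 6 and returns at 11; it builds C4 and C3 from an acetyl group and C2 from an aldehyde. Stille coupling of 6 with tributyl(1-ethoxyvinyl)stannane (PdCl2(PPh3)2, DMF, 90 °C) should give (R)-3-[4-(benzyloxy)-3-(1-ethoxyvinyl)-2,6-dihydroxyphenyl]-3-phenylpropanoic acid F2. Dilute aqueous HCl hydrolyses the enol ether to (R)-3-[3-acetyl-4-(benzyloxy)-2,6-dihydroxyphenyl]-3-phenylpropanoic acid F3. Claisen–Schmidt condensation with 4-(benzyloxy)benzaldehyde (KOH, EtOH, rt) leads to the chalcone (R)-3-[4-(benzyloxy)-3-{(E)-3-[4-(benzyloxy)phenyl]prop-2-enoyl}-2,6-dihydroxyphenyl]-3-phenylpropanoic acid F4; the hydroxide also reopens any lactone formed in the acidic hydrolysis. Oxidative cyclisation of the chalcone with catalytic I2 in DMSO at 110 °C then gives 11. Here too the carbonyl group is flanked by only one free hydroxyl, the one next to the chain-bearing carbon, so the regiochemistry is unchanged.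

Step 4. The mono-iodide is still a strongly activated phenoxide and may take up a second iodine. The liberated dihydroxy acid may also close to a lactone during acidification and concentration, and the lactone would later be opened by diethylamine to an amide. The fallback sets out from 5 and returns at 6; it iodinates a neutral, less activated lactone and uses the lactone as the storage form. Acidification of 5 gives (R)-3-[4-(benzyloxy)-2,6-dihydroxyphenyl]-3-phenylpropanoic acid F5. Catalytic TsOH in toluene at 50 °C closes it to (R)-7-(benzyloxy)-5-hydroxy-4-phenylchroman-2-one F6; both hydroxyls give the same lactone. N-Iodosuccinimide (1.0 equiv, MeCN, 0 °C) iodinates the single free phenol at C6, giving (R)-7-(benzyloxy)-5-hydroxy-6-iodo-4-phenylchroman-2-one F7, or at C8, giving (R)-7-(benzyloxy)-5-hydroxy-8-iodo-4-phenylchroman-2-one F8. The site does not matter, because opening of either lactone with NaOH in THF/H2O, followed by careful acidification, leads to the same acid 6.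

**Further compounds**

F1 | step 3 | trisodium (Z)-3-[4-(benzyloxy)-2,6-dioxidophenyl]-3-phenylprop-2-enoate | [Na+].[Na+].[Na+].[O-]C(=O)/C=C(/c1ccccc1)c1c([O-])cc(OCc2ccccc2)cc1[O-]
F2 | step 5 | (R)-3-[4-(benzyloxy)-3-(1-ethoxyvinyl)-2,6-dihydroxyphenyl]-3-phenylpropanoic acid | OC(=O)C[C@H](c1ccccc1)c1c(O)cc(OCc2ccccc2)c(C(=C)OCC)c1O
F3 | step 5 | (R)-3-[3-acetyl-4-(benzyloxy)-2,6-dihydroxyphenyl]-3-phenylpropanoic acid | OC(=O)C[C@H](c1ccccc1)c1c(O)cc(OCc2ccccc2)c(C(C)=O)c1O
F4 | step 5 | (R)-3-[4-(benzyloxy)-3-{(E)-3-[4-(benzyloxy)phenyl]prop-2-enoyl}-2,6-dihydroxyphenyl]-3-phenylpropanoic acid | OC(=O)C[C@H](c1ccccc1)c1c(O)cc(OCc2ccccc2)c(C(=O)/C=C/c2ccc(OCc3ccccc3)cc2)c1O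
F5 | step 4 | (R)-3-[4-(benzyloxy)-2,6-dihydroxyphenyl]-3-phenylpropanoic acid | OC(=O)C[C@H](c1ccccc1)c1c(O)cc(OCc2ccccc2)cc1O
F6 | step 4 | (R)-7-(benzyloxy)-5-hydroxy-4-phenylchroman-2-one | O=C1C[C@H](c2ccccc2)c2c(O)cc(OCc3ccccc3)cc2O1
F7 | step 4 | (R)-7-(benzyloxy)-5-hydroxy-6-iodo-4-phenylchroman-2-one | O=C1C[C@H](c2ccccc2)c2c(O)c(I)c(OCc3ccccc3)cc2O1
F8 | step 4 | (R)-7-(benzyloxy)-5-hydroxy-8-iodo-4-phenylchroman-2-one | O=C1C[C@H](c2ccccc2)c2c(O)cc(OCc3ccccc3)c(I)c2O1
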